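**Retrosynthetic overview**

1. Variabilin 23 is cut at the exocyclic C=C into the (S)-α-methyl aldehyde 16 and lithiated 4-methoxy-3-methylfuran-2(5H)-one (aldol, dehydration, O-demethylation last). The butenolide ring is bought intact as 3-methyltetronic acid.
2. The strategy rests on the furan being substituted only at C3, with C2 and C5 bearing hydrogen. Cutting furan C3=C4 leaves O1–C2 as the acetal carbon of an acrolein mixed acetal and O1–C5 as the O–CH2 of a 2-alkylallyl ether (12).
3. Acetal 12 comes from the 2-methylene alcohol 10, made from allylic bromide 7 and the dianion of 2-methylprop-2-en-1-ol.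
4. Bromide 7 comes from (2E,6E)-farnesol: hydroxylation of the terminal E methyl, then hydroxyl-directed asymmetric hydrogenation to set the single stereocentre (S).
5. Ring order: the furan is the only ring formed (step 9), after all allylic oxidation; the tetronate ring is attached afterwards (step 13).

Key step: step 9

Assumption: the facial sense of the hydroxyl-directed Ru–BINAP hydrogenation of the (E)-2-methylallylic alcohol 3 is taken to follow that of geraniol, which assigns (S)-BINAP to the 11S product. The configuration would be checked on 4 (Mosher esters) and the antipodal ligand used if the sense were opposite. Farnesol numbering is used for 2–7.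

**Route**

Step 1
Reactants: 1 (2E,6E)-farnesol
Product: 2 (2E,6E)-farnesyl acetate
Conditions: Ac2O, pyridine, DMAP (cat.), CH2Cl2, 0 → 23 °C
Reagents that add atoms: acetic anhydride, CC(=O)OC(C)=O
Why: DMAP-catalysed O-acetylation of a primary allylic alcohol; the acetate also deactivates the C2=C3 alkene toward the allylic oxidation that follows.

Step 2
Reactants: 2 (2E,6E)-farnesyl acetate
Product: 3 (2E,6E,10E)-12-hydroxy-3,7,11-trimethyldodeca-2,6,10-trien-1-yl acetate
Conditions: SeO2 (0.1 equiv), salicylic acid (0.1 equiv), t-BuOOH (70% aq., 3 equiv), CH2Cl2, 0 → 23 °C, partial conversion, recovered 2 recycled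
Reagents that add atoms: tert-butyl hydroperoxide, CC(C)(C)OO; selenium dioxide, O=[Se]=O
Why: Sharpless catalytic SeO2 allylic oxidation (ene reaction, then [2,3]-sigmatropic shift) should attack the most electron-rich and least hindered terminal alkene at its E methyl group with retention of E geometry, the alkene next to the acetate being deactivated.

Step 3
Reactants: 3 (2E,6E,10E)-12-hydroxy-3,7,11-trimethyldodeca-2,6,10-trien-1-yl acetate
Product: 4 (2E,6E,11S)-12-hydroxy-3,7,11-trimethyldodeca-2,6-dien-1-yl acetate
Conditions: Ru(OAc)2[(S)-BINAP] (1 mol %), H2 (100 atm), MeOH, 20 °C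
Reagents that add atoms: none
Why: Noyori hydroxyl-directed asymmetric hydrogenation, in which only the alkene chelated to the divalent ruthenium alkoxide through the free allylic hydroxyl is reduced, so the isolated alkene and the allylic acetate alkene should remain, and the (S)-BINAP ligand selects the alkene face that sets C11 as S (facial sense as assumed above).

Step 4
Reactants: 4 (2E,6E,11S)-12-hydroxy-3,7,11-trimethyldodeca-2,6-dien-1-yl acetate
Product: 5 (2E,6E,11S)-12-(tert-butyldiphenylsilyloxy)-3,7,11-trimethyldodeca-2,6-dien-1-yl acetate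
Conditions: TBDPSCl, imidazole, DMF, 23 °C
Reagents that add atoms: tert-butyl(chloro)diphenylsilane, CC(C)(C)[Si](Cl)(c1ccccc1)c1ccccc1
Why: Imidazole-promoted silylation of the primary alcohol; the TBDPS ether is chosen to survive the organolithium, PPTS and trifluoroacetic acid used later.

Step 5
Reactants: 5 (2E,6E,11S)-12-(tert-butyldiphenylsilyloxy)-3,7,11-trimethyldodeca-2,6-dien-1-yl acetate
Product: 6 (2E,6E,11S)-12-(tert-butyldiphenylsilyloxy)-3,7,11-trimethyldodeca-2,6-dien-1-ol
Conditions: K2CO3 (0.2 equiv), MeOH, 23 °C
Reagents that add atoms: none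
Why: Base-catalysed transesterification (methanolysis) removes the acetate and leaves the primary TBDPS ether intact.

Step 6
Reactants: 6 (2E,6E,11S)-12-(tert-butyldiphenylsilyloxy)-3,7,11-trimethyldodeca-2,6-dien-1-ol
Product: 7 tert-butyl{[(2S,6E,10E)-12-bromo-2,6,10-trimethyldodeca-6,10-dien-1-yl]oxy}diphenylsilane
Conditions: CBr4, PPh3, CH2Cl2, 0 °C; used crude
Reagents that add atoms: tetrabromomethane, BrC(Br)(Br)Br
Why: Appel bromination, in which bromide displaces the alkoxyphosphonium at the primary allylic carbon by SN2 at 0 °C without allylic transposition or loss of E geometry.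

Step 7
Reactants: 7 the allylic bromide; 8 2-methylprop-2-en-1-ol
Product: 10 (5E,9E,14S)-15-(tert-butyldiphenylsilyloxy)-6,10,14-trimethyl-2-methylidenepentadeca-5,9-dien-1-ol, via dilithiated 2-methylprop-2-en-1-ol 9 (not isolated)
Conditions: 8 (3 equiv), n-BuLi (6 equiv), TMEDA, Et2O, 0 → 23 °C; then 7 in THF, −78 → 0 °C; H2O
Reagents that add atoms: none
Why: Alkylation of the alkoxide-assisted allylic dianion of methallyl alcohol, whose two carbanion termini are equivalent, with the primary allylic bromide by SN2 at low temperature, which disfavours SN2′ attack at the hindered C3 position.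

Step 8
Reactants: 10 the 2-methylene alcohol; 11 acrolein diethyl acetal
Product: 12 mixed ethyl 2-alkylallyl acetal of acrolein on the (S)-silyloxy chain (both acetal epimers)
Conditions: 11 (10 equiv), PPTS (5 mol %), toluene, 40 °C, reduced pressure (EtOH removed)
Reagents that add atoms: none
Why: Acid-catalysed transacetalisation, driven to single exchange by excess acetal and removal of ethanol; the new acetal centre forms as both epimers, which is of no consequence because it becomes sp2 in step 9.

Step 9
Reactants: 12 the mixed acetal diene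
Product: 14 tert-butyl{[(2S,6E,10E)-13-(furan-3-yl)-2,6,10-trimethyltrideca-6,10-dien-1-yl]oxy}diphenylsilane, via 2-ethoxy-2,5-dihydrofuran 13 (not isolated)
Conditions: second-generation Grubbs catalyst RuCl2(=CHPh)(PCy3)(H2IMes) (5 mol %), CH2Cl2 (0.02 M), 40 °C; then CF3CO2H (10 mol %), 23 °C
Reagents that add atoms: none
Why: The ruthenium benzylidene initiates at the unhindered acetal vinyl group, and the resulting alkylidene adds intramolecularly to the 1,1-disubstituted alkene through a ruthenacyclobutane whose cycloreversion releases ethylene and forms furan C3=C4 within 2-ethoxy-2,5-dihydrofuran 13. Trifluoroacetic acid then ionises the cyclic acetal to an oxocarbenium ion, and loss of a proton from the ring O–CH2 with release of ethanol gives the aromatic furan. The closest known reaction type is the ring-closing metathesis of mixed allylic acetals of acrolein followed by acid-promoted loss of alcohol to give furans. The one ring is closed as a five-membered ring by olefin metathesis between two terminal alkenes joined through the acetal O–C–O unit, giving an endocyclic trisubstituted alkene. No stereocentre is formed, since the acetal carbon becomes sp2 so that both epimers of 12 converge, and the remote S centre is not involved. The step needs the catalyst to engage only the two terminal alkenes, which the substrate secures because the trisubstituted chain alkenes react far more slowly and could close only to rings of eight or more members, and it needs the acid kept catalytic so that the silyl ether and chain alkenes survive.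

Step 10
Reactants: 14 the furanyl chain TBDPS ether
Product: 15 (2S,6E,10E)-13-(furan-3-yl)-2,6,10-trimethyltrideca-6,10-dien-1-ol
Conditions: Bu4NF, THF, 23 °C
Reagents that add atoms: none
Why: Fluoride-mediated desilylation driven by the strong Si–F bond; the furan and alkenes are inert to it.

Step 11
Reactants: 15 the furanyl chain alcohol
Product: 16 (2S,6E,10E)-13-(furan-3-yl)-2,6,10-trimethyltrideca-6,10-dienal
Conditions: Dess–Martin periodinane, NaHCO3, CH2Cl2, 0 → 23 °C; used at once
Reagents that add atoms: none
Why: Dess–Martin oxidation under buffered, near-neutral conditions should give the α-methyl aldehyde without epimerisation and without touching the furan.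

Step 12
Reactants: 17 3-methyltetronic acid
Product: 18 4-methoxy-3-methylfuran-2(5H)-one
Conditions: Me2SO4, K2CO3, acetone, reflux
Reagents that add atoms: dimethyl sulfate, COS(=O)(=O)OC
Why: O-methylation of the vinylogous acid with a hard methylating agent gives the methyl tetronate, which masks the acidic hydroxyl for the enolate chemistry.

Step 13
Reactants: 16 the (S)-aldehyde; 18 4-methoxy-3-methylfuran-2(5H)-one
Product: 20 5-[(2S,6E,10E)-13-(furan-3-yl)-1-hydroxy-2,6,10-trimethyltrideca-6,10-dien-1-yl]-4-methoxy-3-methylfuran-2(5H)-one (diastereomer mixture), via lithium 4-methoxy-3-methylfuran-2-olate 19 (not isolated)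
Conditions: 18 (1.3 equiv), LiN(i-Pr)2 (1.2 equiv), THF, −78 °C; then 16, −78 °C; AcOH, −78 °C
Reagents that add atoms: none
Why: Vinylogous aldol addition of the C5-lithiated methyl tetronate (a 2-furanolate), which should add through C5 to the aldehyde at −78 °C faster than it enolises it; the two new centres form unselectively and are both removed in step 14, while the S centre is kept.

Step 14
Reactants: 20 the aldol adduct
Product: 22 (5Z)-5-[(2S,6E,10E)-13-(furan-3-yl)-2,6,10-trimethyltrideca-6,10-dien-1-ylidene]-4-methoxy-3-methylfuran-2(5H)-one, via methanesulfonate of the aldol adduct 21 (not isolated)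
Conditions: MsCl, Et3N, CH2Cl2, 0 °C; then DBU, 23 °C
Reagents that add atoms: none
Why: Mesylation followed by E1cB elimination through the C5 furanolate, which should favour the Z alkylidene because the E isomer places the chain against the 4-methoxy group; all diastereomers of 20 converge.

Step 15
Reactants: 22 the (Z)-ylidene methyl tetronate
Product: 23 variabilin
Conditions: NaSPr, DMF, 23 → 50 °C; then 1 M HCl
Reagents that add atoms: none
Why: SN2 O-demethylation by the soft thiolate at the methyl group of the vinylogous ester, with the stabilised tetronate as leaving group and acidification to the tetronic acid; the furan, alkenes and S centre are not affected.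

**Compound list**

1 | (2E,6E)-farnesol | CC(C)=CCC/C(C)=C/CC/C(C)=C/CO | starting material
2 | (2E,6E)-farnesyl acetate | CC(C)=CCC/C(C)=C/CC/C(C)=C/COC(C)=O | intermediate
3 | (2E,6E,10E)-12-hydroxy-3,7,11-trimethyldodeca-2,6,10-trien-1-yl acetate | OC/C(C)=C/CC/C(C)=C/CC/C(C)=C/COC(C)=O | intermediate
4 | (2E,6E,11S)-12-hydroxy-3,7,11-trimethyldodeca-2,6-dien-1-yl acetate | OC[C@@H](C)CCC/C(C)=C/CC/C(C)=C/COC(C)=O | intermediate
5 | (2E,6E,11S)-12-(tert-butyldiphenylsilyloxy)-3,7,11-trimethyldodeca-2,6-dien-1-yl acetate | CC(C)(C)[Si](c1ccccc1)(c1ccccc1)OC[C@@H](C)CCC/C(C)=C/CC/C(C)=C/COC(C)=O | intermediate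
6 | (2E,6E,11S)-12-(tert-butyldiphenylsilyloxy)-3,7,11-trimethyldodeca-2,6-dien-1-ol | CC(C)(C)[Si](c1ccccc1)(c1ccccc1)OC[C@@H](C)CCC/C(C)=C/CC/C(C)=C/CO | intermediate
7 | tert-butyl{[(2S,6E,10E)-12-bromo-2,6,10-trimethyldodeca-6,10-dien-1-yl]oxy}diphenylsilane | CC(C)(C)[Si](c1ccccc1)(c1ccccc1)OC[C@@H](C)CCC/C(C)=C/CC/C(C)=C/CBr | intermediate
8 | 2-methylprop-2-en-1-ol | C=C(C)CO | starting material
9 | dilithiated 2-methylprop-2-en-1-ol (lithium 2-(lithiomethyl)prop-2-en-1-olate) | [Li]CC(=C)CO[Li] | intermediate (not isolated)
10 | (5E,9E,14S)-15-(tert-butyldiphenylsilyloxy)-6,10,14-trimethyl-2-methylidenepentadeca-5,9-dien-1-ol | CC(C)(C)[Si](c1ccccc1)(c1ccccc1)OC[C@@H](C)CCC/C(C)=C/CC/C(C)=C/CCC(=C)CO | intermediate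
11 | acrolein diethyl acetal (3,3-diethoxyprop-1-ene) | C=CC(OCC)OCC | starting material
12 | mixed ethyl 2-alkylallyl acetal of acrolein on the (S)-silyloxy chain, both acetal epimers | CC(C)(C)[Si](c1ccccc1)(c1ccccc1)OC[C@@H](C)CCC/C(C)=C/CC/C(C)=C/CCC(=C)COC(OCC)C=C | intermediate
13 | 4-alkyl-2-ethoxy-2,5-dihydrofuran on the (S)-silyloxy chain, both epimers | CC(C)(C)[Si](c1ccccc1)(c1ccccc1)OC[C@@H](C)CCC/C(C)=C/CC/C(C)=C/CCC1=CC(OCC)OC1 | intermediate (not isolated)
14 | tert-butyl{[(2S,6E,10E)-13-(furan-3-yl)-2,6,10-trimethyltrideca-6,10-dien-1-yl]oxy}diphenylsilane | CC(C)(C)[Si](c1ccccc1)(c1ccccc1)OC[C@@H](C)CCC/C(C)=C/CC/C(C)=C/CCc1ccoc1 | intermediate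
15 | (2S,6E,10E)-13-(furan-3-yl)-2,6,10-trimethyltrideca-6,10-dien-1-ol | OC[C@@H](C)CCC/C(C)=C/CC/C(C)=C/CCc1ccoc1 | intermediate
16 | (2S,6E,10E)-13-(furan-3-yl)-2,6,10-trimethyltrideca-6,10-dienal | O=C[C@@H](C)CCC/C(C)=C/CC/C(C)=C/CCc1ccoc1 | intermediate
17 | 3-methyltetronic acid (4-hydroxy-3-methylfuran-2(5H)-one) | CC1=C(O)COC1=O | starting material
18 | 4-methoxy-3-methylfuran-2(5H)-one | CC1=C(OC)COC1=O | intermediate
19 | lithium 4-methoxy-3-methylfuran-2-olate | [Li]Oc1occ(OC)c1C | intermediate (not isolated)
20 | 5-[(2S,6E,10E)-13-(furan-3-yl)-1-hydroxy-2,6,10-trimethyltrideca-6,10-dien-1-yl]-4-methoxy-3-methylfuran-2(5H)-one, mixture at C5 and the carbinol carbon | CC1=C(OC)C(C(O)[C@@H](C)CCC/C(C)=C/CC/C(C)=C/CCc2ccoc2)OC1=O | intermediate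
21 | methanesulfonate of 20 | CC1=C(OC)C(C(OS(C)(=O)=O)[C@@H](C)CCC/C(C)=C/CC/C(C)=C/CCc2ccoc2)OC1=O | intermediate (not isolated)
22 | (5Z)-5-[(2S,6E,10E)-13-(furan-3-yl)-2,6,10-trimethyltrideca-6,10-dien-1-ylidene]-4-methoxy-3-methylfuran-2(5H)-one | CC1=C(OC)/C(=C/[C@@H](C)CCC/C(C)=C/CC/C(C)=C/CCc2ccoc2)OC1=O | intermediate
23 | variabilin, (5Z)-5-[(2S,6E,10E)-13-(furan-3-yl)-2,6,10-trimethyltrideca-6,10-dien-1-ylidene]-4-hydroxy-3-methylfuran-2(5H)-one | CC1=C(O)/C(=C/[C@@H](C)CCC/C(C)=C/CC/C(C)=C/CCc2ccoc2)OC1=O | target

**Step count**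

Total: 15 steps. Longest linear sequence: 14 steps (steps 1–11 and 13–15 from farnesol); step 12 is a one-step side branch.

**Steps most likely to fail**

Step 3 (asymmetric hydrogenation). Enantioface discrimination on a 2-methyl-substituted allylic alcohol may be insufficient, the facial sense may differ from the geraniol model, or the alkene may migrate before hydrogen is delivered, eroding the enantiomeric purity of the only stereocentre. The fallback sets out from 3 and comes back at 4. Alcohol 3 is oxidised with MnO2 to the enal (2E,6E,10E)-3,7,11-trimethyl-12-oxododeca-2,6,10-trien-1-yl acetate F1. Pinnick oxidation (NaClO2, NaH2PO4, 2-methylbut-2-ene) then gives the tiglic-acid-type (2E,6E,10E)-12-acetoxy-2,6,10-trimethyldodeca-2,6,10-trienoic acid F2. Carboxylate-directed hydrogenation with Ru(OAc)2[(S)-H8-BINAP], a substrate class for which the S ligand is known to give the (S)-2-methyl acid, should furnish (2S,6E,10E)-12-acetoxy-2,6,10-trimethyldodeca-6,10-dienoic acid F3. Activation with ClCO2Et and Et3N gives the mixed ethyl carbonic anhydride F4, and NaBH4 at 0 °C reduces it to 4 without touching the acetate or the alkenes.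

Step 7 (dianion alkylation). The strongly basic, aggregated dianion may give SN2′ attack, elimination or halogen–metal exchange with homocoupling of the allylic bromide instead of clean substitution. The fallback sets out from 6 and comes back at 10, forming the neighbouring C–C bond instead. MnO2 oxidation of 6 gives (2E,6E,11S)-12-(tert-butyldiphenylsilyloxy)-3,7,11-trimethyldodeca-2,6-dienal F5. Wittig methylenation with Ph3P=CH2 gives the terminal 1,3-diene tert-butyl{[(2S,6E,10E)-2,6,10-trimethyltrideca-6,10,12-trien-1-yl]oxy}diphenylsilane F6. 9-BBN hydroborates only the monosubstituted terminal alkene to give the B-alkyl-9-borabicyclo[3.3.1]nonane F7. B-alkyl Suzuki–Miyaura coupling of F7 with commercial 2-bromoprop-2-en-1-ol (PdCl2(dppf), aqueous K3PO4, THF/DMF) then gives 10.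

Step 9 (ring-closing metathesis and aromatisation). The catalyst may engage the trisubstituted chain alkenes or give intermolecular cross-metathesis of the terminal alkenes, and the acid stage may cause partial desilylation or acid-induced degradation of the polyene. The fallback sets out from 7 and comes back at 14, introducing the furan ready-made instead of building it. Commercial furan-3-ylmethanol is converted with SOCl2 and pyridine into 3-(chloromethyl)furan F8. Magnesium in THF turns F8 into (furan-3-ylmethyl)magnesium chloride F9. Li2CuCl4-catalysed coupling of F9 with bromide 7 at the primary allylic carbon (THF, −20 → 0 °C) gives 14 directly.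

**Further compounds**

F1 | step 3 | (2E,6E,10E)-3,7,11-trimethyl-12-oxododeca-2,6,10-trien-1-yl acetate | O=C/C(C)=C/CC/C(C)=C/CC/C(C)=C/COC(C)=O
F2 | step 3 | (2E,6E,10E)-12-acetoxy-2,6,10-trimethyldodeca-2,6,10-trienoic acid | OC(=O)/C(C)=C/CC/C(C)=C/CC/C(C)=C/COC(C)=O
F3 | step 3 | (2S,6E,10E)-12-acetoxy-2,6,10-trimethyldodeca-6,10-dienoic acid | OC(=O)[C@@H](C)CCC/C(C)=C/CC/C(C)=C/COC(C)=O
F4 | step 3 | mixed ethyl carbonic anhydride of F3 | CCOC(=O)OC(=O)[C@@H](C)CCC/C(C)=C/CC/C(C)=C/COC(C)=O
F5 | step 7 | (2E,6E,11S)-12-(tert-butyldiphenylsilyloxy)-3,7,11-trimethyldodeca-2,6-dienal | CC(C)(C)[Si](c1ccccc1)(c1ccccc1)OC[C@@H](C)CCC/C(C)=C/CC/C(C)=C/C=O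
F6 | step 7 | tert-butyl{[(2S,6E,10E)-2,6,10-trimethyltrideca-6,10,12-trien-1-yl]oxy}diphenylsilane | CC(C)(C)[Si](c1ccccc1)(c1ccccc1)OC[C@@H](C)CCC/C(C)=C/CC/C(C)=C/C=C
F7 | step 7 | 9-[(3E,7E,12S)-13-(tert-butyldiphenylsilyloxy)-4,8,12-trimethyltrideca-3,7-dien-1-yl]-9-borabicyclo[3.3.1]nonane | CC(C)(C)[Si](c1ccccc1)(c1ccccc1)OC[C@@H](C)CCC/C(C)=C/CC/C(C)=C/CCB1C2CCCC1CCC2
F8 | step 9 | 3-(chloromethyl)furan | ClCc1ccoc1
F9 | step 9 | (furan-3-ylmethyl)magnesium chloride | Cl[Mg]Cc1ccoc1
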